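The earlier runs and the new flask were computed from invented constants; the scatter is artificial.

The blue run has converted 15.5 % of its substrates at 12.0 min. The amber run, with twice the coupling partner of the blue run, has converted 26.9 % at 10.0 min.

the same everywhere: left-handed substrate 0.10 M; right-handed substrate 0.10 M; racemization catalyst 0.20 mM; precatalyst 0.12 mM

| run | coupling partner | remark | time |
|---|---|---|---|
| amber | 0.30 M | the very flask that is asked about, followed so far |  |
| blue | 0.15 M | run made earlier |  |
| flask | 0.300 M |  | 30 min |

| run | time / min | left-handed substrate / % | right-handed substrate / % | left-handed product / % |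
|---|---|---|---|---|
| amber | 0.667 | 48.8 | 48.5 | 0.5 |
| amber | 2.00 | 46.5 | 45.8 | 6.5 |
| amber | 3.00 | 43.8 | 43.5 | 8.7 |
| amber | 5.00 | 40.2 | 39.0 | 12.7 |
| amber | 6.00 | 38.3 | 38.4 | 11.6 |
| amber | 10.0 | 36.3 | 36.8 | 17.8 |
| blue | 1.00 | 48.8 | 51.0 | 1.3 |
| blue | 1.50 | 48.4 | 48.7 | 0.8 |
| blue | 2.50 | 46.0 | 47.3 | 5.0 |
| blue | 4.00 | 44.7 | 46.6 | 4.7 |
| blue | 8.00 | 43.7 | 45.4 | 8.6 |
| blue | 12.0 | 42.6 | 41.9 | 9.0 |

(each reading ± 1 percentage point)

- part of the left-handed substrate and right-handed substrate charged together that has reacted at 30 min
- excess of left-handed product over right-handed product in the product at 30 min
- excess of right-handed substrate over left-handed substrate among what is left of the two at 30 min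

Here is the puzzle. The amber run holds more partner than substrate, and 36.3 % of left-handed substrate still stands at 10.0 min, yet conversion is flattening near a quarter. I read this as the partner leaving by its second way, decomposition. I take both ways to run in proportion to the partner, so at a given catalyst charge and a fairly steady substrate level I expect their ratio to hold however much partner is charged. I take the blue run as nearly over, which is a reading with its scatter, and balance its partner:

partner in product = 0.0310 M

coupling odds = partner in product / partner decomposed = 0.261

These coupling odds, partner coupled per partner decomposed, carry over to the flask, which is the amber run followed on to 30 min: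

conversion = odds / (1 + odds) × partner charged / substrates charged = 31.0 %

The forecast stands a little above my figure, with 32 % reacted, a product excess of 28 % and a substrate excess of 0.3 %, holding that “the partner is decomposing with k about 0.2 per min”.

The flask gives 27.5 % reacted, a product excess of 23.6 % and a substrate excess of 0 %, so the forecast holds within its margins.

    coupling partner + free catalyst + right-handed substrate → free catalyst + right-handed product (k = 85.0 L² mol⁻² s⁻¹)
    left-handed substrate + racemization catalyst ⇌ right-handed substrate + racemization catalyst, rate k2*[racemization catalyst]*[left-handed substrate] forward; the back reaction follows from the equilibrium constant (k = 38.0 L mol⁻¹ s⁻¹)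
    coupling partner + free catalyst + left-handed substrate → free catalyst + left-handed product (k = 140 L² mol⁻² s⁻¹)
    precatalyst ⇌ free catalyst (K = 1.20, k = 0.00620 s⁻¹)
    coupling partner → decomposed reagent (k = 0.00390 s⁻¹)

At 30.0 min, decomposition uses partner 5.9 times as fast as coupling with left-handed substrate. Less partner remains in the flask, at 0.013 % of its charge, than right-handed substrate, at 72 %: the partner is the limiting reagent, though its charge is larger than that of the two substrates together. The neighbour charged with 3.0 × 10⁻⁵ M of precatalyst has a quarter of the precatalyst of the flask, and free catalyst stands there at 54.5 % of the catalyst charged, the same share as in the flask, so I scale the odds to 0.0651, which gives 9.17 %. The computed neighbour flask gives 9.24 %.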